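I start from the easy end, the last noon reading, and ask what share of the remaining D turns into E each hour.

the same everywhere: Q 3.2 mM (held)

|  | D | X | remark | time |
|---|---|---|---|---|
| noon | 0.010 M | 0.010 M | run made earlier |  |
| flask | 0.020 M | 0.020 M |  | 12 h |

noon run (percent of the D and X together charged): time / h: E / % = 0.200: 0; 0.500: 0; 1.00: 2.0; 1.50: 2.4; 2.00: 5.1; 3.00: 7.4; 4.00: 9.9

(scatter of a reading: 0.5 percentage points)

* amount of E in percent of the D and X together charged, at 40 min, 3.0 h and 12 h

- Z is single-handed; D and X are mirror images of each other, charged as a racemate, each of them at the stated concentration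
- at the start none of Q is in solution
- the handed part of Z does not stay in what it makes, so the products of the two hands are mirror images too

D is half of the charge, and the noon run shows E at 9.9% after 4.00 h. Counting E against that half gives the pace, the share of the remaining D that becomes E per hour (a first-order constant): 0.0552 /h. I assume the pace does not change with the charge, so the flask at 12 h should show E at 24.2%.

The forecast gives 1.2%, 7.4% and 24.5%, and mine at 12 h lies slightly lower. It assumes first order, so that “percent conversion is independent of concentration”.

The flask gives 0.723%, 5.51% and 23.1%.

    Z + D → E (k = 52.0 /M/h)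
    Q ⇌ Z, rate k2*(csat - [Z]) (kL = 0.650 /h)
    D ⇌ G (K = 0.510, k = 0.260 /h)
    X ⇌ G (K = 0.510, k = 0.260 /h)
    Z + X → L (k = 26.0 /M/h)

The same sum on the flask's figure at 12 h gives a pace of 0.0517 /h, beside the pace of 0.0552 /h read off the noon reading, which carries its scatter. In this flask the relaxation half-life of X and G by the step X ⇌ G alone is 0.900 h, far shorter than the 9.3 h half-life of D by the turning of Z + D into E at 12.0 h, and at 120 h E stands at 63.4%, more than the half D was of the charge.

Readings and results are calculated on assumed constants; noise was put on by code.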